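The data are calculated with constants of no real substance, noise included.

If a flask stops early with substrate still in it, I ask what has been spent, and here I suspect the partner.

| setting | south | south-east | east | flask |
|---|---|---|---|---|
| left-handed substrate | 0.10 M | 0.40 M | 0.20 M | 0.20 M |
| right-handed substrate | 0.10 M | 0.40 M | 0.20 M | 0.20 M |
| partner | 3 equiv | 3 equiv | 1.5 equiv | 3.00 equiv |
| free catalyst | 0.93 mol% | 0.93 mol% | 0.93 mol% | 0.93 mol% |
| remark | run made earlier | run made earlier | run made earlier |  |
| time |  |  |  | 4.0 min |

- south (time / min: left-handed substrate / %, left-handed product / %, right-handed substrate / %): 0.417: 42, 8, 45; 0.833: 40, 8, 43; 2.00: 39, 7, 45; 5.00: 42, 10, 44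
- south-east (time / min: left-handed substrate / %, left-handed product / %, right-handed substrate / %): 0.417: 13, 33, 27; 0.833: 15, 33, 25; 2.00: 13, 38, 22; 5.00: 16, 37, 23
- east (time / min: left-handed substrate / %, left-handed product / %, right-handed substrate / %): 0.667: 39, 14, 41; 1.50: 38, 7, 42; 3.00: 39, 12, 41; 5.00: 38, 9, 41

(standard deviation of a reading: 1.5 percentage points)

- free catalyst is single-handed; left-handed substrate and right-handed substrate are mirror images of each other, charged as a racemate, each of them at the stated concentration
- the numbers in the tables scatter with a standard deviation of 1.5 percentage points

1. conversion of left-handed substrate and right-handed substrate together at 4.0 min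
2. amount of left-handed product at 4.0 min, in percent of the left-handed substrate and right-handed substrate together charged
3. amount of right-handed substrate at 4.0 min, in percent of the left-handed substrate and right-handed substrate together charged

The substrates of the east run hold still within the scatter, at a conversion of 20.2%. Counting one partner per substrate turned, that took 27.0% of the partner charged, which is odds of 0.370. I call this number the partner odds: partner that made product for each partner lost some other way. I expect it to grow with catalyst and with substrate at hand.

The south-east run tests that. At twice the east substrate concentrations, with 3 equiv of partner against 1.5 equiv and a conversion of 61.5%, it reads 0.695, where scaling with catalyst and substrate promises 1.48. So one number does not carry that far, but this flask starts at the east substrate concentrations and differs from the east run in partner.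

The east share put straight into this flask gives 40.5% conversion. That leaves less substrate on average, so I go round once, scaling the odds to 0.328, and I commit to 37.1%. The forecast is lower: 33% conversion, 18% left-handed product and 36% right-handed substrate, with “the extent set by the concentrations”.

The flask gives 33.8% conversion, 20.1% left-handed product and 36.4% right-handed substrate.

    partner + catalyst intermediate A → free catalyst + left-handed product (k = 61.0 L mol⁻¹ s⁻¹)
    partner → decomposed reagent (k = 0.0960 s⁻¹)
    free catalyst + left-handed substrate ⇌ catalyst intermediate A (K = 1.70 L mol⁻¹, k = 11000 L mol⁻¹ s⁻¹)
    partner + catalyst intermediate B → free catalyst + right-handed product (k = 20.0 L mol⁻¹ s⁻¹)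
    free catalyst + right-handed substrate ⇌ catalyst intermediate B (K = 3.20 L mol⁻¹, k = 1800 L mol⁻¹ s⁻¹)

The partner odds of this flask come to 0.291, against 0.370 in the east run. Scaled with catalyst to the neighbour holding 0.56 mol%, they give 22.4% conversion, and that neighbour gives 23.2%. In the flask the partner, the limiting reagent, stands at 5.29% of its charge at 0.400 min and at 0% at 4.00 min, less than the 60% of the charged left-handed substrate still there, unbound. The flask is at rest: at 40.0 min it still shows 20.1% left-handed product, 36.4% right-handed substrate and 33.8% conversion.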